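**Plan**

- Feature: the only ring is the 1,2-dioxolane O1–O2–C3–C4–C5. C3 (Me, CH2CO2H) and C5 (Me, C16 chain, chain carbons C1′–C16′) are both fully substituted, with trans methyls. With both arms cut back to CH2CH2OH the ring is C2-symmetric, and each O–C bond is the invertive opening of a 2-methyloxetane whose ring carbons are the arm.
- Cuts: C9′=C10′ (Julia–Kocienski), C2′–C3′ (Wittig, then diimide), acid arm back to the aldehyde, giving a C2-symmetric dialdehyde and diol. Then O1–C5 (ring closure) and O2–C3 (intermolecular) lead to an (R,R)-bis-oxetane plus H2O2. Each oxetane goes back to a methyl ketone plus two ylide CH2 units, ending at the ketal of ethyl acetoacetate.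
- Forward: ketone, first oxetane, second ketone, second oxetane, H2O2 stitches the dioxolane, one arm olefinated and the other oxidised, chain saturated, triene installed last.
- Stereochemistry: both ring centres come from catalyst-controlled Corey–Chaykovsky epoxidation (steps 2 and 4), with retention in the ring expansion and inversion at each centre in step 5. The 11E and 13E bonds come from the dienal and 9E from the Julia–Kocienski step.

Key step: step 5

Remark: LaLi3[(S)-binaphthoxide]3 is assumed to deliver CH2 to the methyl ketone face that gives the (S)-2-alkyl-2-methyloxirane; if its sense is the opposite, the (R)-binaphthoxide complex is used in steps 2 and 4.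

**Route**

Step 1
Reactants: 1 ethyl (2-methyl-1,3-dioxolan-2-yl)acetate
Product: 3 1-(2-methyl-1,3-dioxolan-2-yl)propan-2-one, via Weinreb amide 2 (not isolated)
Conditions: MeNH(OMe)·HCl, i-PrMgCl, THF, −20 °C; then MeMgBr, −20 to 0 °C; aq. NH4Cl
Reagents that add atoms: methylmagnesium bromide, C[Mg]Br
Why: The chloromagnesium amide turns the ester into the Weinreb amide in the flask, and its chelated adduct with MeMgBr survives until work-up, so the acylation stops at the methyl ketone (Weinreb ketone synthesis).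

Step 2
Reactants: 3 1-(2-methyl-1,3-dioxolan-2-yl)propan-2-one
Product: 5 (2R)-2-methyl-2-[(2-methyl-1,3-dioxolan-2-yl)methyl]oxetane, via epoxide 4 (not isolated)
Conditions: Me3S(O)I/NaH (preformed ylide), LaLi3[(S)-binaphthoxide]3 (5 mol %), (2,4,6-(MeO)3C6H2)3P=O, 5 Å MS, THF, rt; then more ylide and catalyst, 45 °C
Reagents that add atoms: trimethylsulfoxonium iodide (both CH2 units, through its ylide), C[S+](C)(C)=O.[I-]
Why: Catalytic asymmetric Corey–Chaykovsky epoxidation of the methyl ketone should set the quaternary centre as the (S)-epoxide under catalyst control, and a second ylide opens the epoxide at CH2 so that the tertiary alkoxide displaces DMSO (4-exo-tet ring expansion) with retention, giving the (R)-oxetane.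

Step 3
Reactants: 5 (2R)-2-methyl-2-[(2-methyl-1,3-dioxolan-2-yl)methyl]oxetane
Product: 6 1-[(2R)-2-methyloxetan-2-yl]propan-2-one
Conditions: PPTS (cat.), acetone/H2O, 40 °C
Reagents that add atoms: water, O
Why: Mild acid-catalysed ketal hydrolysis frees the second methyl ketone, the weak acid being chosen so that the 2,2-disubstituted oxetane is not ionised.

Step 4
Reactants: 6 1-[(2R)-2-methyloxetan-2-yl]propan-2-one
Product: 8 (2R,2′R)-2,2′-methylenebis(2-methyloxetane), via epoxy oxetane 7 (not isolated)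
Conditions: Me3S(O)I/NaH (preformed ylide), LaLi3[(S)-binaphthoxide]3 (5 mol %), (2,4,6-(MeO)3C6H2)3P=O, 5 Å MS, THF, rt; then more ylide and catalyst, 45 °C
Reagents that add atoms: trimethylsulfoxonium iodide (both CH2 units, through its ylide), C[S+](C)(C)=O.[I-]
Why: The same catalyst-controlled Corey–Chaykovsky epoxidation and ylide ring expansion should give the same sense at the new centre and hence the C2-symmetric (R,R) isomer, any wrong-sense addition ending as the meso diastereomer, which is removed here or after step 5.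

Step 5
Reactants: 8 (2R,2′R)-2,2′-methylenebis(2-methyloxetane)
Product: 10 2,2′-[(3S,5S)-3,5-dimethyl-1,2-dioxolane-3,5-diyl]di(ethan-1-ol), via hydroperoxy oxetane 9 (not isolated)
Conditions: H2O2 (dry, in Et2O, about 1.2 equiv), TMSOTf (0.3 equiv), Et2O, −78 to −20 °C
Reagents that add atoms: hydrogen peroxide, OO
Why: One TMSOTf-activated oxetane is opened by H2O2 at its tertiary carbon with inversion (borderline SN2 on a tight ion pair) to give hydroperoxy oxetane 9, whose OOH then opens the second activated oxetane at its tertiary carbon, again with inversion, which forms the second O–C bond and closes the 1,2-dioxolane. The closest known reaction types are the Lewis-acid perhydrolysis of 2,2-disubstituted oxetanes to 3-hydroperoxy alkanols and the intramolecular opening of oxetanes by tethered hydroperoxides. The ring closes in the 5-exo-tet mode, the breaking oxetane C–O bond lying outside the forming five-membered ring. Both new stereocentres are controlled by the configuration of the oxetane carbons (R,R from steps 2 and 4) through stereospecific inversion, so the methyl groups and the two hydroxyethyl arms should each end trans, as the (3S,5S) diol. The step needs tertiary over primary C–O cleavage, secured by the cation-stabilising alkyl groups on the oxetane carbon under Lewis acid activation, and it needs the tethered hydroperoxide to win over external H2O2 and over the freed primary hydroxyl, secured by about one equivalent of H2O2 at low temperature, the five-membered transition state and the higher nucleophilicity of the hydroperoxide. Because 10 is C2-symmetric its two ring carbons are equivalent, and the carbon closed in the second event is carried forward as the chain-bearing C5.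

Step 6
Reactants: 10 2,2′-[(3S,5S)-3,5-dimethyl-1,2-dioxolane-3,5-diyl]di(ethan-1-ol)
Product: 11 2,2′-[(3R,5R)-3,5-dimethyl-1,2-dioxolane-3,5-diyl]diacetaldehyde
Conditions: Dess–Martin periodinane (2.5 equiv), CH2Cl2, 0 °C to rt
Reagents that add atoms: none
Why: Dess–Martin oxidation of both primary alcohols is non-basic, leaves the O–O bond alone and cannot epimerise the fully substituted ring carbons.

Step 7
Reactants: 12 1,7-dibromoheptane; 13 1-phenyl-1H-tetrazole-5-thiol
Product: 14 5-[(7-bromoheptyl)sulfanyl]-1-phenyl-1H-tetrazole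
Conditions: K2CO3, acetone, rt (12 in threefold excess)
Reagents that add atoms: none
Why: S-Alkylation (SN2) of the soft thiolate with an excess of the dibromide should give the mono-sulfide.

Step 8
Reactants: 14 5-[(7-bromoheptyl)sulfanyl]-1-phenyl-1H-tetrazole
Product: 15 triphenyl{7-[(1-phenyl-1H-tetrazol-5-yl)sulfanyl]heptyl}phosphonium bromide
Conditions: PPh3, MeCN, reflux; recrystallised free of PPh3
Reagents that add atoms: triphenylphosphine, c1ccccc1P(c1ccccc1)c1ccccc1
Why: Quaternisation (SN2) of triphenylphosphine by the primary bromide gives the Wittig salt.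

Step 9
Reactants: 11 2,2′-[(3R,5R)-3,5-dimethyl-1,2-dioxolane-3,5-diyl]diacetaldehyde; 15 triphenyl{7-[(1-phenyl-1H-tetrazol-5-yl)sulfanyl]heptyl}phosphonium bromide
Product: 17 2-[(3R,5S)-3,5-dimethyl-5-{(2Z)-9-[(1-phenyl-1H-tetrazol-5-yl)sulfanyl]non-2-en-1-yl}-1,2-dioxolan-3-yl]acetaldehyde, via phosphorus ylide 16 (not isolated)
Conditions: 15, NaN(SiMe3)2, THF, −78 to 0 °C; then added slowly to 11 (2 equiv), THF, −78 °C
Reagents that add atoms: none
Why: Wittig olefination of one of the two homotopic aldehyde groups by the limiting non-stabilised ylide at −78 °C, where carbonyl addition should outrun enolisation; the (Z) geometry is irrelevant because step 11 reduces the alkene, and unreacted 11 is recovered.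

Step 10
Reactants: 17 2-[(3R,5S)-3,5-dimethyl-5-{(2Z)-9-[(1-phenyl-1H-tetrazol-5-yl)sulfanyl]non-2-en-1-yl}-1,2-dioxolan-3-yl]acetaldehyde
Product: 18 2-[(3R,5S)-3,5-dimethyl-5-{(2Z)-9-[(1-phenyl-1H-tetrazol-5-yl)sulfanyl]non-2-en-1-yl}-1,2-dioxolan-3-yl]acetic acid
Conditions: NaClO2, NaH2PO4, 2-methyl-2-butene, t-BuOH/H2O, 0 °C to rt
Reagents that add atoms: sodium chlorite, [Na+].[O-]Cl=O
Why: Pinnick oxidation converts the remaining aldehyde into the acid under buffered, non-basic conditions, 2-methyl-2-butene scavenging HOCl so that alkene and sulfide are spared.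

Step 11
Reactants: 18 2-[(3R,5S)-3,5-dimethyl-5-{(2Z)-9-[(1-phenyl-1H-tetrazol-5-yl)sulfanyl]non-2-en-1-yl}-1,2-dioxolan-3-yl]acetic acid
Product: 19 2-[(3R,5S)-3,5-dimethyl-5-{9-[(1-phenyl-1H-tetrazol-5-yl)sulfanyl]nonyl}-1,2-dioxolan-3-yl]acetic acid
Conditions: 2-nitrobenzenesulfonohydrazide (excess), Et3N, CH2Cl2, rt
Reagents that add atoms: none
Why: Diimide reduction: diimide made in the flask adds H2 to the unpolarised C=C by concerted syn transfer and leaves the O–O bond, the sulfide and the acid untouched.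

Step 12
Reactants: 19 2-[(3R,5S)-3,5-dimethyl-5-{9-[(1-phenyl-1H-tetrazol-5-yl)sulfanyl]nonyl}-1,2-dioxolan-3-yl]acetic acid
Product: 20 2-[(3R,5S)-3,5-dimethyl-5-{9-[(1-phenyl-1H-tetrazol-5-yl)sulfonyl]nonyl}-1,2-dioxolan-3-yl]acetic acid
Conditions: 30% H2O2, (NH4)6Mo7O24·4H2O (cat.), EtOH, 0 °C to rt
Reagents that add atoms: hydrogen peroxide, OO
Why: (NH4)6Mo7O24-catalysed sulfide-to-sulfone oxidation with H2O2, to which the di-tertiary peroxide and the carboxylic acid are inert.

Step 13
Reactants: 20 2-[(3R,5S)-3,5-dimethyl-5-{9-[(1-phenyl-1H-tetrazol-5-yl)sulfonyl]nonyl}-1,2-dioxolan-3-yl]acetic acid; 21 (2E,4E)-hepta-2,4-dienal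
Product: 22 2-[(3R,5S)-5-[(9E,11E,13E)-hexadeca-9,11,13-trien-1-yl]-3,5-dimethyl-1,2-dioxolan-3-yl]acetic acid
Conditions: KN(SiMe3)2 (2.2 equiv), DME, −78 °C; then 21, −78 °C to rt; aq. NH4Cl then dilute HCl; cat. I2, CH2Cl2, rt
Reagents that add atoms: none
Why: Julia–Kocienski olefination: the α-sulfonyl carbanion (formed after the carboxylate) adds to the dienal, and Smiles rearrangement with loss of SO2 and the tetrazolone should give the (E)-alkene, with catalytic iodine equilibrating any 9Z isomer to the all-(E) triene while 11E and 13E come from 21.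

**Compound list**

1 | ethyl (2-methyl-1,3-dioxolan-2-yl)acetate | CCOC(=O)CC1(C)OCCO1 | starting material
2 | N-methoxy-N-methyl-2-(2-methyl-1,3-dioxolan-2-yl)acetamide | CON(C)C(=O)CC1(C)OCCO1 | intermediate
3 | 1-(2-methyl-1,3-dioxolan-2-yl)propan-2-one | CC(=O)CC1(C)OCCO1 | intermediate
4 | (2S)-2-methyl-2-[(2-methyl-1,3-dioxolan-2-yl)methyl]oxirane | CC1(C[C@@]2(C)CO2)OCCO1 | intermediate
5 | (2R)-2-methyl-2-[(2-methyl-1,3-dioxolan-2-yl)methyl]oxetane | CC1(C[C@@]2(C)CCO2)OCCO1 | intermediate
6 | 1-[(2R)-2-methyloxetan-2-yl]propan-2-one | CC(=O)C[C@@]1(C)CCO1 | intermediate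
7 | (2R)-2-methyl-2-{[(2S)-2-methyloxiran-2-yl]methyl}oxetane | O1C[C@]1(C)C[C@@]2(C)CCO2 | intermediate
8 | (2R,2′R)-2,2′-methylenebis(2-methyloxetane) | O1CC[C@]1(C)C[C@@]2(C)CCO2 | intermediate
9 | (3S)-3-hydroperoxy-3-methyl-4-[(2R)-2-methyloxetan-2-yl]butan-1-ol | OCC[C@@](OO)(C)C[C@@]1(C)CCO1 | intermediate
10 | 2,2′-[(3S,5S)-3,5-dimethyl-1,2-dioxolane-3,5-diyl]di(ethan-1-ol) | OCC[C@@]1(C)C[C@](C)(CCO)OO1 | intermediate
11 | 2,2′-[(3R,5R)-3,5-dimethyl-1,2-dioxolane-3,5-diyl]diacetaldehyde | O=CC[C@@]1(C)C[C@](C)(CC=O)OO1 | intermediate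
12 | 1,7-dibromoheptane | BrCCCCCCCBr | starting material
13 | 1-phenyl-1H-tetrazole-5-thiol | Sc1nnnn1-c1ccccc1 | starting material
14 | 5-[(7-bromoheptyl)sulfanyl]-1-phenyl-1H-tetrazole | BrCCCCCCCSc1nnnn1-c1ccccc1 | intermediate
15 | triphenyl{7-[(1-phenyl-1H-tetrazol-5-yl)sulfanyl]heptyl}phosphonium bromide | [Br-].c1ccccc1[P+](c1ccccc1)(c1ccccc1)CCCCCCCSc1nnnn1-c1ccccc1 | intermediate
16 | triphenyl{7-[(1-phenyl-1H-tetrazol-5-yl)sulfanyl]heptylidene}phosphorane | c1ccccc1P(c1ccccc1)(c1ccccc1)=CCCCCCCSc1nnnn1-c1ccccc1 | intermediate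
17 | 2-[(3R,5S)-3,5-dimethyl-5-{(2Z)-9-[(1-phenyl-1H-tetrazol-5-yl)sulfanyl]non-2-en-1-yl}-1,2-dioxolan-3-yl]acetaldehyde | c1ccccc1-n1nnnc1SCCCCCC/C=C\C[C@@]1(C)C[C@](C)(CC=O)OO1 | intermediate
18 | 2-[(3R,5S)-3,5-dimethyl-5-{(2Z)-9-[(1-phenyl-1H-tetrazol-5-yl)sulfanyl]non-2-en-1-yl}-1,2-dioxolan-3-yl]acetic acid | c1ccccc1-n1nnnc1SCCCCCC/C=C\C[C@@]1(C)C[C@](C)(CC(=O)O)OO1 | intermediate
19 | 2-[(3R,5S)-3,5-dimethyl-5-{9-[(1-phenyl-1H-tetrazol-5-yl)sulfanyl]nonyl}-1,2-dioxolan-3-yl]acetic acid | c1ccccc1-n1nnnc1SCCCCCCCCC[C@@]1(C)C[C@](C)(CC(=O)O)OO1 | intermediate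
20 | 2-[(3R,5S)-3,5-dimethyl-5-{9-[(1-phenyl-1H-tetrazol-5-yl)sulfonyl]nonyl}-1,2-dioxolan-3-yl]acetic acid | c1ccccc1-n1nnnc1S(=O)(=O)CCCCCCCCC[C@@]1(C)C[C@](C)(CC(=O)O)OO1 | intermediate
21 | (2E,4E)-hepta-2,4-dienal | CC/C=C/C=C/C=O | starting material
22 | 2-[(3R,5S)-5-[(9E,11E,13E)-hexadeca-9,11,13-trien-1-yl]-3,5-dimethyl-1,2-dioxolan-3-yl]acetic acid | CC/C=C/C=C/C=C/CCCCCCCC[C@@]1(C)C[C@](C)(CC(=O)O)OO1 | target

**Step count**

Total: 13 steps (11 in the main line, 2 for the phosphonium salt). Longest linear sequence: 11 steps (steps 1–6 and 9–13).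

**Steps most likely to fail**

Step 5. The second oxetane carbon may ionise before the hydroperoxide arrives, which would lose the stereochemical fidelity and give the cis isomer. The activated second oxetane may also be intercepted by the freed primary hydroxyl or by a second H2O2, and the tertiary hydroperoxide may fragment under acid. The fallback sets out from ketone 6 and comes back at diol 10. It makes the two O–C bonds in separate known operations and completes the second ring carbon by C–C bond formation on a peroxycarbenium ion. H2O2 and TMSOTf open the oxetane of 6 with inversion, and the β-hydroperoxy ketone closes to the peroxy hemiketal (5S)-5-(2-hydroxyethyl)-3,5-dimethyl-1,2-dioxolan-3-ol F1. Ac2O and pyridine give the diacetate 2-[(3S)-5-acetoxy-3,5-dimethyl-1,2-dioxolan-3-yl]ethyl acetate F2. SnCl4 and allyltrimethylsilane give 2-[(3S,5S)-3,5-dimethyl-5-(prop-2-en-1-yl)-1,2-dioxolan-3-yl]ethyl acetate F3, which is separated from its C5 epimer. Ozonolysis with NaBH4 work-up gives 2-[(3S,5S)-5-(2-hydroxyethyl)-3,5-dimethyl-1,2-dioxolan-3-yl]ethyl acetate F4, and K2CO3 in MeOH gives 10.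

Step 4. The basic ylide and catalyst may enolise the β-oxetanyl ketone, after which β-elimination would open the first oxetane. Catalyst control may also be eroded by the resident stereocentre or by coordination of the oxetane oxygen. The fallback sets out from 6 and comes back at 8 without a basic carbon nucleophile. Catalytic enantioselective allylboration (allyl-B(OiPr)2, the suitable antipode of 3,3′-dibromo-BINOL) should give (2R)-2-methyl-1-[(2R)-2-methyloxetan-2-yl]pent-4-en-2-ol F5. Ozonolysis with NaBH4 work-up gives (3R)-3-methyl-4-[(2R)-2-methyloxetan-2-yl]butane-1,3-diol F6. TsCl and pyridine give (3R)-3-hydroxy-3-methyl-4-[(2R)-2-methyloxetan-2-yl]butyl 4-methylbenzenesulfonate F7, and KOtBu closes the second oxetane with retention at the carbinol carbon to give 8. Only one tertiary alkoxide is present and the other oxygen is already locked in the first oxetane, so no six-membered ether can form.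

Step 9. Both aldehyde arms may be olefinated, and an aldehyde arm that waits unreacted beside the basic ylide may lose the peroxide by β-elimination. The fallback sets out from 10 and comes back at 18, with the second arm kept as a non-enolisable silyl ether during the olefination. NaH and TBSCl give 2-[(3S,5S)-5-(2-{[tert-butyl(dimethyl)silyl]oxy}ethyl)-3,5-dimethyl-1,2-dioxolan-3-yl]ethan-1-ol F8. Dess–Martin oxidation gives 2-[(3R,5S)-5-(2-{[tert-butyl(dimethyl)silyl]oxy}ethyl)-3,5-dimethyl-1,2-dioxolan-3-yl]acetaldehyde F9. Wittig reaction with ylide 16 gives tert-butyl{2-[(3S,5S)-3,5-dimethyl-5-{(2Z)-9-[(1-phenyl-1H-tetrazol-5-yl)sulfanyl]non-2-en-1-yl}-1,2-dioxolan-3-yl]ethoxy}dimethylsilane F10. HF·pyridine gives 2-[(3S,5S)-3,5-dimethyl-5-{(2Z)-9-[(1-phenyl-1H-tetrazol-5-yl)sulfanyl]non-2-en-1-yl}-1,2-dioxolan-3-yl]ethan-1-ol F11, and TEMPO with PhI(OAc)2 in wet MeCN oxidises it to acid 18.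

Further compounds
F1 | step 5 | (5S)-5-(2-hydroxyethyl)-3,5-dimethyl-1,2-dioxolan-3-ol (both C3 epimers) | OCC[C@@]1(C)CC(C)(O)OO1
F2 | step 5 | 2-[(3S)-5-acetoxy-3,5-dimethyl-1,2-dioxolan-3-yl]ethyl acetate (both C5 epimers) | CC(=O)OCC[C@@]1(C)CC(C)(OC(C)=O)OO1
F3 | step 5 | 2-[(3S,5S)-3,5-dimethyl-5-(prop-2-en-1-yl)-1,2-dioxolan-3-yl]ethyl acetate | CC(=O)OCC[C@@]1(C)C[C@](C)(CC=C)OO1
F4 | step 5 | 2-[(3S,5S)-5-(2-hydroxyethyl)-3,5-dimethyl-1,2-dioxolan-3-yl]ethyl acetate | CC(=O)OCC[C@@]1(C)C[C@](C)(CCO)OO1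
F5 | step 4 | (2R)-2-methyl-1-[(2R)-2-methyloxetan-2-yl]pent-4-en-2-ol | C=CC[C@](O)(C)C[C@@]1(C)CCO1
F6 | step 4 | (3R)-3-methyl-4-[(2R)-2-methyloxetan-2-yl]butane-1,3-diol | OCC[C@](O)(C)C[C@@]1(C)CCO1
F7 | step 4 | (3R)-3-hydroxy-3-methyl-4-[(2R)-2-methyloxetan-2-yl]butyl 4-methylbenzenesulfonate | Cc1ccc(cc1)S(=O)(=O)OCC[C@](O)(C)C[C@@]1(C)CCO1
F8 | step 9 | 2-[(3S,5S)-5-(2-{[tert-butyl(dimethyl)silyl]oxy}ethyl)-3,5-dimethyl-1,2-dioxolan-3-yl]ethan-1-ol | CC(C)(C)[Si](C)(C)OCC[C@@]1(C)C[C@](C)(CCO)OO1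
F9 | step 9 | 2-[(3R,5S)-5-(2-{[tert-butyl(dimethyl)silyl]oxy}ethyl)-3,5-dimethyl-1,2-dioxolan-3-yl]acetaldehyde | CC(C)(C)[Si](C)(C)OCC[C@@]1(C)C[C@](C)(CC=O)OO1
F10 | step 9 | tert-butyl{2-[(3S,5S)-3,5-dimethyl-5-{(2Z)-9-[(1-phenyl-1H-tetrazol-5-yl)sulfanyl]non-2-en-1-yl}-1,2-dioxolan-3-yl]ethoxy}dimethylsilane | CC(C)(C)[Si](C)(C)OCC[C@@]1(C)C[C@](C)(C/C=C\CCCCCCSc2nnnn2-c2ccccc2)OO1
F11 | step 9 | 2-[(3S,5S)-3,5-dimethyl-5-{(2Z)-9-[(1-phenyl-1H-tetrazol-5-yl)sulfanyl]non-2-en-1-yl}-1,2-dioxolan-3-yl]ethan-1-ol | OCC[C@@]1(C)C[C@](C)(C/C=C\CCCCCCSc2nnnn2-c2ccccc2)OO1
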